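**Plan**

1. Numbering: chain C1 (ester carbon) to C22; dioxane ring O1–O2–C3–C4–C5–C6, where ring C3–C6 are chain C3–C6 (C3 bears CH2CO2Me, C6 bears OMe and the C7–C22 chain).
2. Retrosynthesis, first cut O2–C3: the ring oxygen on C3 lies β to the C1 carbonyl and the O–O unit hangs on the ketal carbon C6 (a masked ketone), so ring O1–O2–C3–C4–C5–C6 is the 6-exo-trig peroxa-Michael adduct of a C6 methoxy hydroperoxide onto a C2=C3 enoate.
3. Further cuts: C6–OOH/C6–OMe (back to the C6 ketone), C2=C3 (Wittig), C5–C6 (Grignard on a Weinreb amide), C11–C12 (Sonogashira), C12=C13 (Takai).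
4. Forward: the C12–C22 vinyl iodide and hex-5-ynoic acid are joined, the chain is grown to an achiral open-chain keto enoate, the ketone becomes a racemic methoxy hydroperoxide, and the only ring is closed at the end.
5. Stereochemistry: C3 (S) comes from a chiral bifunctional base catalyst in the ring closure; C6 (R) is relayed from C3 by acid equilibration of the peroxyketal to the epimer with axial OMe and both carbon chains equatorial; 12E comes from the Takai olefination.

Key step: step 9

Assumption: the C6 epimers of the 3-methoxy-1,2-dioxane interconvert under acid with methanol without touching C3, and the (3S,6R) epimer (anomeric axial OMe, C3 and C6 carbon chains equatorial) is the more stable one.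

Catalyst of step 9: 1-[3,5-bis(trifluoromethyl)phenyl]-3-[3,3-dimethyl-1-{[tris(4-methoxyphenyl)-λ5-phosphanylidene]amino}butan-2-yl]urea, a bifunctional iminophosphorane made from tert-leucine. The sense of induction cannot be predicted with confidence, so of its two antipodes (from L- or D-tert-leucine) the one that gives 3S is to be fixed in the first run.

**Route**

Step 1
Reactants: 1 dec-9-en-1-ol
Product: 2 dec-9-enal
Conditions: TEMPO (2,2,6,6-tetramethylpiperidin-1-oxyl, 10 mol%), PhI(OAc)2, CH2Cl2, rt
Reagents that add atoms: none
Why: Oxoammonium-mediated oxidation of a primary alcohol should stop at the aldehyde and leave the terminal alkene untouched.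

Step 2
Reactants: 2 dec-9-enal
Product: 3 (E)-1-iodoundeca-1,10-diene
Conditions: CrCl2 (6 equiv), CHI3 (2 equiv), THF/1,4-dioxane, 0 °C to rt
Reagents that add atoms: iodoform (IC(I)I)
Why: Takai olefination: the geminal dichromium species from CHI3 and CrCl2 adds to the aldehyde and eliminates to give mainly the (E)-vinyl iodide, which sets the 12E alkene; the remote terminal alkene is inert.

Step 3
Reactants: 4 hex-5-ynoic acid
Product: 5 N-methoxy-N-methylhex-5-ynamide
Conditions: MeNH(OMe)·HCl, EDCI·HCl, Et3N, 4-(dimethylamino)pyridine (cat.), CH2Cl2, 0 °C to rt
Reagents that add atoms: N,O-dimethylhydroxylamine hydrochloride (CNOC.Cl)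
Why: Carbodiimide amide coupling should give the Weinreb amide, which later stops organomagnesium addition at the ketone stage.

Step 4
Reactants: 5 N-methoxy-N-methylhex-5-ynamide; 3 (E)-1-iodoundeca-1,10-diene
Product: 6 (7E)-N-methoxy-N-methylheptadeca-7,16-dien-5-ynamide
Conditions: PdCl2(PPh3)2 (3 mol%), CuI (6 mol%), Et3N, THF, rt
Reagents that add atoms: none
Why: Sonogashira coupling of a terminal alkyne with an (E)-vinyl iodide proceeds with retention of alkene geometry, tolerates the Weinreb amide, and removes the acidic alkyne hydrogen before the Grignard step.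

Step 5
Reactants: 6 (7E)-N-methoxy-N-methylheptadeca-7,16-dien-5-ynamide; 7 2-(2-bromoethyl)-1,3-dioxolane
Product: 9 (9E)-1-(1,3-dioxolan-2-yl)nonadeca-9,18-dien-7-yn-3-one, via Grignard reagent 8 (not isolated)
Conditions: 7, Mg, THF, below 30 °C; then 6, THF, 0 °C; sat. aq NH4Cl
Reagents that add atoms: none
Why: Grignard addition to a Weinreb amide gives a stable chelated tetrahedral adduct that collapses to the ketone only on work-up, so the acetal Grignard (a propanal homoenolate equivalent) should add once and form the C5–C6 bond.

Step 6
Reactants: 9 (9E)-1-(1,3-dioxolan-2-yl)nonadeca-9,18-dien-7-yn-3-one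
Product: 10 (10E)-4-oxoicosa-10,19-dien-8-ynal
Conditions: 2 M aq HCl, THF, rt
Reagents that add atoms: water (O)
Why: Acid-catalysed acetal hydrolysis should free the aldehyde while the ketone, the conjugated enyne and the terminal alkene are stable to dilute acid at room temperature.

Step 7
Reactants: 10 (10E)-4-oxoicosa-10,19-dien-8-ynal; 11 methyl (triphenylphosphoranylidene)acetate
Product: 12 methyl (2E,12E)-6-oxodocosa-2,12,21-trien-10-ynoate
Conditions: CH2Cl2, rt
Reagents that add atoms: none
Why: Wittig olefination with a stabilised ylide is selective for the aldehyde over the ketone and should give the (E)-enoate needed as the Michael acceptor.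

Step 8
Reactants: 12 methyl (2E,12E)-6-oxodocosa-2,12,21-trien-10-ynoate
Product: 13 methyl (2E,12E)-6-hydroperoxy-6-methoxydocosa-2,12,21-trien-10-ynoate (racemic at C6)
Conditions: urea–H2O2 (3 equiv), Sc(OTf)3 (10 mol%), MeOH, rt
Reagents that add atoms: urea–hydrogen peroxide (NC(N)=O.OO), which supplies hydrogen peroxide (OO); methanol (CO)
Why: Lewis-acid-catalysed methoxy-hydroperoxidation of a ketone (three-component peroxyketalisation) has close precedent on 6-oxo-2-enoates and should leave the enoate, the enyne and the alkene untouched; C6 is formed without control.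

Step 9
Reactants: 13 methyl (2E,12E)-6-hydroperoxy-6-methoxydocosa-2,12,21-trien-10-ynoate (racemic at C6)
Product: 14 methyl 2-[(3S)-6-[(6E)-hexadeca-6,15-dien-4-yn-1-yl]-6-methoxy-1,2-dioxan-3-yl]acetate (both C6 epimers)
Conditions: bifunctional iminophosphorane catalyst defined above (10 mol%), toluene, −20 °C to 0 °C
Reagents that add atoms: none
Why: Proposed new method: the iminophosphorane nitrogen deprotonates the hydroperoxide of 13 to a chiral aminophosphonium peroxide ion pair while the urea N–H bonds bind the ester carbonyl, the peroxide oxygen adds to C3 of the (E)-enoate, and the ester enolate is protonated by the aminophosphonium N–H, which frees the catalyst. The closest known reaction types are the enantioselective intramolecular oxa-Michael addition of alcohols to α,β-unsaturated esters under bifunctional iminophosphorane catalysis and the achiral amine-promoted closure of methoxy hydroperoxides onto enoates; the hydroperoxide is more acidic and, through the α-effect, more nucleophilic than the alcohols of the former, and a urea instead of a thiourea donor avoids oxidation at sulfur. The 1,2-dioxane ring (O1–O2–C3–C4–C5–C6) closes in the 6-exo-trig mode through a chair-like transition state. The new stereocentre C3 is set by the catalyst, which differentiates the two faces of the C2=C3 bond, whereas C6 is not touched and stays as both epimers. The step needs catalyst control to outweigh the weak 1,4-induction from C6, so that both enantiomers of 13 close with the same sense at C3, and it needs enolate protonation to outrun epoxide formation by attack of the enolate on the O–O bond; the remote position of C6, the fixed (E)-geometry with two-point binding of ester and peroxide, and the ion-paired proton source next to the enolate should secure this.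

Step 10
Reactants: 14 methyl 2-[(3S)-6-[(6E)-hexadeca-6,15-dien-4-yn-1-yl]-6-methoxy-1,2-dioxan-3-yl]acetate (both C6 epimers)
Product: 15 methyl 2-[(3S,6R)-6-[(6E)-hexadeca-6,15-dien-4-yn-1-yl]-6-methoxy-1,2-dioxan-3-yl]acetate
Conditions: camphor-10-sulfonic acid (10 mol%), MeOH (5 equiv), CH2Cl2, rt; chromatography, minor C6 epimer resubmitted
Reagents that add atoms: methanol (CO)
Why: Acid-catalysed transketalisation (anomerisation) at the peroxyketal carbon C6, through a peroxycarbenium or ring-opened oxocarbenium ion, leaves the C3–O bond intact and should drive the mixture to the epimer with anomeric axial OMe and both carbon chains equatorial, so 6R is set by thermodynamic relay from C3.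

**Compound list**

1 | dec-9-en-1-ol | C=CCCCCCCCCO | starting material
2 | dec-9-enal | C=CCCCCCCCC=O | intermediate
3 | (E)-1-iodoundeca-1,10-diene | C=CCCCCCCC/C=C/I | intermediate
4 | hex-5-ynoic acid | C#CCCCC(=O)O | starting material
5 | N-methoxy-N-methylhex-5-ynamide | C#CCCCC(=O)N(C)OC | intermediate
6 | (7E)-N-methoxy-N-methylheptadeca-7,16-dien-5-ynamide | C=CCCCCCCC/C=C/C#CCCCC(=O)N(C)OC | intermediate
7 | 2-(2-bromoethyl)-1,3-dioxolane | BrCCC1OCCO1 | starting material
8 | [2-(1,3-dioxolan-2-yl)ethyl]magnesium bromide | Br[Mg]CCC1OCCO1 | intermediate
9 | (9E)-1-(1,3-dioxolan-2-yl)nonadeca-9,18-dien-7-yn-3-one | C=CCCCCCCC/C=C/C#CCCCC(=O)CCC1OCCO1 | intermediate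
10 | (10E)-4-oxoicosa-10,19-dien-8-ynal | C=CCCCCCCC/C=C/C#CCCCC(=O)CCC=O | intermediate
11 | methyl (triphenylphosphoranylidene)acetate | COC(=O)C=P(c1ccccc1)(c1ccccc1)c1ccccc1 | starting material
12 | methyl (2E,12E)-6-oxodocosa-2,12,21-trien-10-ynoate | C=CCCCCCCC/C=C/C#CCCCC(=O)CC/C=C/C(=O)OC | intermediate
13 | methyl (2E,12E)-6-hydroperoxy-6-methoxydocosa-2,12,21-trien-10-ynoate, racemic at C6 | C=CCCCCCCC/C=C/C#CCCCC(OC)(OO)CC/C=C/C(=O)OC | intermediate
14 | methyl 2-[(3S)-6-[(6E)-hexadeca-6,15-dien-4-yn-1-yl]-6-methoxy-1,2-dioxan-3-yl]acetate, both C6 epimers | C=CCCCCCCC/C=C/C#CCCCC1(OC)CC[C@@H](CC(=O)OC)OO1 | intermediate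
15 | methyl 2-[(3S,6R)-6-[(6E)-hexadeca-6,15-dien-4-yn-1-yl]-6-methoxy-1,2-dioxan-3-yl]acetate | C=CCCCCCCC/C=C/C#CCCC[C@]1(OC)CC[C@@H](CC(=O)OC)OO1 | target

**Step count and risks**

Total steps: 10. Longest linear sequence: 9 steps (steps 1, 2, 4, 5, 6, 7, 8, 9, 10, from dec-9-en-1-ol).

Steps most likely to fail:

Step 9. The catalyst may fail to override the substrate's own bias from C6, or an uncatalysed background closure may compete, either of which lowers the enantiofacial selectivity at C3. The peroxide anion may also attack the aminophosphonium centre and destroy the catalyst, or the enolate may attack the O–O bond and form an epoxide. Fallback with known chemistry: setting out from 13, the established amine-promoted closure (Et2NH, CF3CH2OH, rt) should give the racemic dioxane as a mixture of C6 epimers F1. Acid equilibration with methanol, as for 14, should converge F1 to the racemate, that is 15 together with its antipode F2. Preparative HPLC on a chiral stationary phase (cellulose tris(3,5-dimethylphenylcarbamate)) should then remove F2 and come back to the route at 15.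

Step 10. The thermodynamic bias between the C6 epimers may be incomplete, or acid may open the dioxane by solvolysis and the peroxide may be lost. Fallback: setting out from 14, ionisation with trimethylsilyl triflate (cat.) in CH2Cl2 at −78 °C in the presence of methoxytrimethylsilane should generate the cyclic peroxycarbenium ion at C6. Kinetic axial capture by the silyl ether then replaces equilibrium control by stereoelectronic control and should come back to the route at 15. This fallback makes no new compound (F0).

Step 8. Over-reaction to the geminal dihydroperoxide or the dimethyl ketal may occur, methanol or hydrogen peroxide may add to the enoate, or the ring may close prematurely without the catalyst. Fallback: setting out from 12, ketalisation with HC(OMe)3 and pyridinium p-toluenesulfonate in MeOH should give methyl (2E,12E)-6,6-dimethoxydocosa-2,12,21-trien-10-ynoate F3. Perhydrolysis of this ketal with one equivalent of ethereal H2O2 and catalytic camphor-10-sulfonic acid in Et2O at 0 °C exchanges a single methoxy group under stoichiometric control and should come back to the route at 13.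

Further compounds
F1 | step 9 | methyl 2-[6-[(6E)-hexadeca-6,15-dien-4-yn-1-yl]-6-methoxy-1,2-dioxan-3-yl]acetate, racemic mixture of C6 epimers | C=CCCCCCCC/C=C/C#CCCCC1(OC)CCC(CC(=O)OC)OO1
F2 | step 9 | methyl 2-[(3R,6S)-6-[(6E)-hexadeca-6,15-dien-4-yn-1-yl]-6-methoxy-1,2-dioxan-3-yl]acetate | C=CCCCCCCC/C=C/C#CCCC[C@@]1(OC)CC[C@H](CC(=O)OC)OO1
F0 | step 10 | none | none
F3 | step 8 | methyl (2E,12E)-6,6-dimethoxydocosa-2,12,21-trien-10-ynoate | C=CCCCCCCC/C=C/C#CCCCC(OC)(OC)CC/C=C/C(=O)OC
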